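The vessel is closed, stirred and isothermal, and the three new flasks differ in free base: 1.10, 2.20 and 4.40 of the electrophile charge, against 1.50 in larch and 6.80 in birch.

all flasks: electrophile 0.010 M

| flask | nucleophile | free base | remark | time |
|---|---|---|---|---|
| larch | 0.011 M | 0.015 M | run made earlier |  |
| birch | 0.011 M | 0.068 M | run made earlier |  |
| Friday's | 0.0110 M | 0.0110 M |  | 20 min |
| Saturday's | 0.0110 M | 0.0220 M |  | 20 min |
| Sunday's | 0.0110 M | 0.0440 M |  | 20 min |

| run | time / min | electrophile / % | target / % |
|---|---|---|---|
| larch | 0.667 | 38.6 | 53.7 |
| larch | 2.00 | 17.8 | 66.3 |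
| larch | 4.00 | 8.7 | 70.3 |
| larch | 5.00 | 6.5 | 70.9 |
| larch | 8.00 | 3.2 | 72.7 |
| larch | 10.0 | 0.9 | 72.2 |
| birch | 0.833 | 27.4 | 63.7 |
| birch | 1.33 | 18.9 | 69.7 |
| birch | 2.00 | 10.5 | 75.3 |
| birch | 4.00 | 4.6 | 79.0 |
| birch | 6.00 | 1.8 | 81.4 |
| birch | 10.0 | 0.4 | 82.0 |

(readings scatter by 0.5 percentage points)

- a reading or a percentage of target counts all its forms, free or not

- part of the electrophile that has reacted at the end, Friday's
- part of the electrophile that has reacted at the end, Saturday's
- part of the electrophile that has reacted at the end, Sunday's
- what raising the concentration of free base from its lowest to its highest value here does to the part of the electrophile that has reacted (changes below 5 percentage points count as none) (it falls / no change / it rises)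

Question: what can be read from larch about the end? Answer: its tail. Larch's electrophile falls from 17.8% at 2.00 min to 3.2% at 8.00 min. Taken as a pseudo-first-order decay, that is 0.286 min⁻¹, so a reading of 2.42 min for the tail half-life, the time in which the electrophile left halves once the fast start is over.

Question: what does the time allowed do with it? Answer: from that early larch reading to 20 min there are 7.44 tail half-lives, which leaves 0.103%.

Follow-up: but Friday's has less free base than larch, and birch, with more, shows a shorter tail of 1.57 min. Answer: then I double the half-life for Friday's. That gives 3.71 half-lives and 1.36% left, an estimate of my own that rests on scattered readings and a doubling of my own choosing. It is less than the margin of 5 percentage points, so I say no change.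

The forecast gives 99.2%, 99.7% and 99.9%, with no change, and holds that “Base therefore changes selectivity and speed, but not the final consumption”. My estimate leaves 98.6% reacted in Friday's, which is less than the forecast's 99.2%.

The flasks give 99.8%, >99.9% and >99.9%: no change, with a change of 0.18 points.

    electrophile + nucleophile → acid set free + target (k = 4.47 M⁻¹ s⁻¹)
    nucleophile + acid set free ⇌ protonated nucleophile, settled at all times (K = 2.25 × 10⁵ M⁻¹)
    acid set free + free base ⇌ salt of the base, settled at all times (K = 63000 M⁻¹)
    crystals ⇌ target, rate k4*(cs4 - [target]) while solid is left; crystals form when [target] > cs4 (solubility = 3.40 mM, k = 0.326 s⁻¹)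
    electrophile + target → side product (k = 0.570 M⁻¹ s⁻¹)

Friday's electrophile goes from 2.00% at 10.0 min to 0.181% at 20.0 min, a half-life of 2.88 min, which is longer than 2.42 min and shorter than the doubled value. The neighbour is Saturday's flask read at 5.00 min. Larch's early reading and 2.42 min leave 7.55% there. The flask holds 4.5%, less than reckoned, so 95.5% has reacted. By 10.0 min Saturday's is down to 0.787%, a half-life of 2.00 min, shorter than larch's.

(The readings were generated by integration on assumed constants, noise included.)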